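We ask first what the flask ends as. The product mixture is what is asked about, so the problem comes first.

| flask | Aj | Ji | Ym | Ul | remark | time |
|---|---|---|---|---|---|---|
| Wednesday's | 0.75 M | 0.75 M | 1.5 M | 75 mM | run made earlier |  |
| Saturday's | 1 M | 1 M | 1.5 M | 75 mM | run made earlier |  |
| teal | 0.50 M | 0.50 M | 2.50 M | 25 mM |  | 40 h |
| green | 0.50 M | 0.50 M | 1.50 M | 75 mM |  | 40 h |

| run | time / h | Ze / % | Ve / % | Aj / % |
|---|---|---|---|---|
| Wednesday's | 3.00 | 19 | 9 | 36 |
| Wednesday's | 6.00 | 37 | 17 | 23 |
| Wednesday's | 8.00 | 46 | 20 | 15 |
| Wednesday's | 12.0 | 55 | 26 | 9 |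
| Wednesday's | 15.0 | 58 | 27 | 6 |
| Saturday's | 1.33 | 9 | 4 | 43 |
| Saturday's | 4.00 | 27 | 14 | 30 |
| Saturday's | 6.00 | 37 | 16 | 25 |
| Saturday's | 10.0 | 45 | 22 | 15 |
| Saturday's | 15.0 | 48 | 23 | 17 |

(each reading ± 1.5 percentage points)

- Ul is single-handed; Aj and Ji are mirror images of each other, charged as a racemate, each of them at the stated concentration
- solid, in amounts per volume of the solution: Ym
- on the list of suspects stand: Eb + Ul + Aj -> Ul + Ze; Eb + Ul + Ji -> Ul + Ve; Ym <-> Eb; Aj <-> Ji
- at the start none of Ym is in solution
- an excess is the difference of the two amounts in percent of their sum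
- an excess is below zero if the other one leads
- no earlier run changes the charge of Ul; that part of a forecast is a guess

1. which of the two ends with the higher excess of Ze over Ve ("neither" if they lie within 2 percentage points) (teal / green / neither)
2. excess of Ze over Ve at the end, teal
3. excess of Ze over Ve at the end, green

Take the run in slow motion. At the start Ym lies undissolved, so Eb has to appear first; then Ul turns Eb and Aj into Ze, and Eb and Ji into Ve. At 3.00 h in Wednesday's run Ze stands at 19 % and Ve at 9 %, so Ze has formed twice as much and Aj should be falling behind Ji. But Aj reads 36 %, and the balance gives Ji 36.0 %. So the exchange between Aj and Ji closes that gap while the products form, which is a dynamic kinetic resolution.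

In the middle of Wednesday's run, then, each new portion of product divides in the same way. Call the excess of Ze over Ve the split, 36.5 % at Wednesday's last reading. It reads 35.7 % at the first reading, with 28.0 % of product, against 85.0 % of product at the last.

Now the end. In Saturday's run Ym is the limiting reagent: it allows 75.0 % of product, the run reaches 71.0 %, and the excess there reads 35.2 %. Short of full conversion, then, Saturday's run still reads close to the split. Green has 1.50 M of Ym and teal 2.50 M, each against 1.00 M of Aj and Ji together. Teal has a third of the Ul, a change that no earlier run shows, so how far teal gets is a guess, but we expect the split in both and no winner.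

The forecast says 36 % (32 % to 40 %) for teal, 35.5 % (31 % to 39 %) for green, and neither, on the ground that “the excess stays selectivity-controlled”.

The flasks give 36.4 % for teal and 35.7 % for green, so the answer is neither.

    Eb + Ul + Aj → Ul + Ze (k = 8.00 /M²/h)
    Eb + Ul + Ji → Ul + Ve (k = 3.70 /M²/h)
    Ym ⇌ Eb, rate k3*(cs3 - [Eb]) while solid is left; crystals form when [Eb] > cs3 (solubility = 0.420 M, k = 1.80 /h)
    Aj ⇌ Ji (k = 2.40 /h)

Teal ends with 9.5 % of its charged Aj left and green with 0.091 %, yet their excesses lie 0.70 percentage points apart. Now take green with 0.38 M of Ym. Against 1.00 M of substrate that allows 38.0 % of product, and the split divides this into Ze 25.9 % and Ve 12.1 %. That flask ends with Ym at 0 %, Ji at 31.0 %, Ze at 25.9 %, Ve at 12.1 %, and an excess of 36.3 %.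

The data stem from a simulated flask with constants of no real substance; the scatter is artificial.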